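**Assumption:** the target has no stereocentre and is achiral, so there is no enantiomer to select; the only stereo-element in the route is the E-alkene of stilbene 11, which is consumed in step 6.

## Retrosynthetic overview

1. 13 ⇐ 12: an aromatic Claisen rearrangement of the 6-O-prenyl ether places the 1,1-dimethylallyl group on C7 (last step).
2. 12 ⇐ 11: the benzofuran is closed as in the presumed biogenesis, by oxidative cyclisation of a 2-hydroxystilbene. It is run on the unprotected polyphenol with the prenyl ether in place; ring A of 11 is mirror-symmetric, so either ortho-hydroxyl gives the same product.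
3. 11 ⇐ 9 + 6: Wittig union of 4-O-prenylated phloroglucinaldehyde 9 with the chroman benzylic bromide 6.
4. 6 ⇐ 4 ⇐ 1: the chroman is closed as in the biogenesis, by acid-induced cyclisation of an ortho-prenylphenol inside a BBr3 cascade; the prenyl group is placed by a linear-selective Suzuki coupling on bromide 1.
5. Ring order: chroman (step 3), then benzofuran (step 6).

## Route

Step 1
Reactants: 1 2-bromo-3,5-dimethoxybenzaldehyde; 2 prenylboronic acid pinacol ester (4,4,5,5-tetramethyl-2-(3-methylbut-2-en-1-yl)-1,3,2-dioxaborolane)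
Product: 3 3,5-dimethoxy-2-(3-methylbut-2-en-1-yl)benzaldehyde
Conditions: Pd(OAc)2 (2 mol %), t-BuXPhos (2-di-tert-butylphosphino-2′,4′,6′-triisopropylbiphenyl, 4 mol %), K3PO4 (3 equiv, aq), THF, 60 °C
Reagents that add atoms: none
Why: Suzuki–Miyaura coupling of an allylboronate, in which the bulky electron-rich phosphine lets the allyl-palladium intermediate settle at its less hindered primary terminus before reductive elimination, so the linear prenyl arene forms and the bromide fixes it at C2.

Step 2
Reactants: 3 3,5-dimethoxy-2-(3-methylbut-2-en-1-yl)benzaldehyde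
Product: 4 [3,5-dimethoxy-2-(3-methylbut-2-en-1-yl)phenyl]methanol
Conditions: NaBH4 (1 equiv), MeOH, 0 °C
Reagents that add atoms: none
Why: Chemoselective borohydride reduction of the aryl aldehyde, which leaves the isolated trisubstituted alkene untouched.

Step 3
Reactants: 4 [3,5-dimethoxy-2-(3-methylbut-2-en-1-yl)phenyl]methanol
Product: 6 (7-hydroxy-2,2-dimethylchroman-5-yl)methyl bromide, via open-chain bromo resorcinol 5 (not isolated)
Conditions: BBr3 (3.5 equiv), CH2Cl2, −78 °C to rt, 12 h; then ice-water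
Reagents that add atoms: boron tribromide, BrB(Br)Br
Why: BBr3 ether cleavage removes both methyl groups and converts the benzylic alcohol into the bromide, while the HBr formed in the flask protonates the prenyl alkene to a tertiary cation that the neighbouring phenol oxygen traps in a Markovnikov six-ring closure (acid-induced ortho-prenylphenol to 2,2-dimethylchroman cyclisation, the laboratory counterpart of the biogenetic prenyl cyclisation); only the oxygen ortho to the prenyl group can close.

Step 4
Reactants: 7 2,4,6-trihydroxybenzaldehyde; 8 prenyl bromide (1-bromo-3-methylbut-2-ene)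
Product: 9 2,6-dihydroxy-4-[(3-methylbut-2-en-1-yl)oxy]benzaldehyde
Conditions: K2CO3 (1.0 equiv), DMF, 0 °C to rt
Reagents that add atoms: none
Why: Williamson O-alkylation, selective because the 4-hydroxyl is the only one not hydrogen-bonded to the aldehyde and is the most acidic, so one equivalent of base and bromide alkylates it and leaves the symmetric 2,6-diol.

Step 5
Reactants: 6 (7-hydroxy-2,2-dimethylchroman-5-yl)methyl bromide; 9 2,6-dihydroxy-4-[(3-methylbut-2-en-1-yl)oxy]benzaldehyde
Product: 11 (E)-2-[2-(7-hydroxy-2,2-dimethylchroman-5-yl)ethenyl]-5-[(3-methylbut-2-en-1-yl)oxy]benzene-1,3-diol, via chroman benzylic phosphonium bromide 10 (not isolated)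
Conditions: PPh3 (1.05 equiv), MeCN, 80 °C; solvent exchanged to THF; then 9 (1.0 equiv), LiN(SiMe3)2 (4.2 equiv), 0 to 60 °C; NH4Cl (aq)
Reagents that add atoms: none
Why: One-pot phosphonium salt formation and Wittig olefination, in which the semi-stabilised benzylide adds to the lithium-chelated salicylaldehyde-type carbonyl and the ortho-phenoxide gives mainly the E-alkene, the isomer carried on.

Step 6
Reactants: 11 (E)-2-[2-(7-hydroxy-2,2-dimethylchroman-5-yl)ethenyl]-5-[(3-methylbut-2-en-1-yl)oxy]benzene-1,3-diol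
Product: 12 2-(7-hydroxy-2,2-dimethylchroman-5-yl)-6-[(3-methylbut-2-en-1-yl)oxy]-1-benzofuran-4-ol
Conditions: Pd(OAc)2 (10 mol %), NaOAc (1 equiv), O2 (1 atm), DMSO, 50 °C
Reagents that add atoms: none
Why: Wacker-type aerobic oxidative cyclisation (anti oxypalladation of the stilbene by an ortho-phenol in a 5-endo closure that puts palladium on C3 syn to the C2 hydrogen, then β-hydride elimination and reoxidation of zerovalent palladium by O2), the oxygen counterpart of the Hegedus indole synthesis and a laboratory mimic of the stilbene-to-arylbenzofuran oxidation; the two ortho-hydroxyls of ring A are equivalent, so only one benzofuran can form.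

Step 7
Reactants: 12 2-(7-hydroxy-2,2-dimethylchroman-5-yl)-6-[(3-methylbut-2-en-1-yl)oxy]-1-benzofuran-4-ol
Product: 13 2-(7-hydroxy-2,2-dimethylchroman-5-yl)-7-(2-methylbut-3-en-2-yl)-1-benzofuran-4,6-diol (CNP0300714.0)
Conditions: PhNEt2, 190 °C (sealed tube, argon), 1–2 h
Reagents that add atoms: none
Why: Aromatic Claisen rearrangement, whose [3,3] shift inverts the allyl unit so the prenyl ether delivers a 1,1-dimethylallyl group to an ortho carbon; C7 is preferred over C5 because the C6–C7 bond of a benzofuran has the higher double-bond character (as with 2-naphthyl and 7-coumarinyl allyl ethers) and is the less hindered site, and no para shift is possible because C3a is a ring-fusion carbon.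

## Compound list

1 | 2-bromo-3,5-dimethoxybenzaldehyde | O=Cc1cc(OC)cc(OC)c1Br | starting material
2 | prenylboronic acid pinacol ester | CC(C)=CCB1OC(C)(C)C(C)(C)O1 | starting material
3 | 3,5-dimethoxy-2-(3-methylbut-2-en-1-yl)benzaldehyde | O=Cc1cc(OC)cc(OC)c1CC=C(C)C | intermediate
4 | [3,5-dimethoxy-2-(3-methylbut-2-en-1-yl)phenyl]methanol | OCc1cc(OC)cc(OC)c1CC=C(C)C | intermediate
5 | 5-(bromomethyl)-4-(3-methylbut-2-en-1-yl)benzene-1,3-diol (not isolated) | BrCc1cc(O)cc(O)c1CC=C(C)C | intermediate
6 | (7-hydroxy-2,2-dimethylchroman-5-yl)methyl bromide | BrCc1cc(O)cc2OC(C)(C)CCc12 | intermediate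
7 | 2,4,6-trihydroxybenzaldehyde | O=Cc1c(O)cc(O)cc1O | starting material
8 | prenyl bromide (1-bromo-3-methylbut-2-ene) | CC(C)=CCBr | starting material
9 | 2,6-dihydroxy-4-[(3-methylbut-2-en-1-yl)oxy]benzaldehyde | O=Cc1c(O)cc(OCC=C(C)C)cc1O | intermediate
10 | [(7-hydroxy-2,2-dimethylchroman-5-yl)methyl]triphenylphosphonium bromide (not isolated) | [Br-].Oc1cc(C[P+](c2ccccc2)(c2ccccc2)c2ccccc2)c2CCC(C)(C)Oc2c1 | intermediate
11 | (E)-2-[2-(7-hydroxy-2,2-dimethylchroman-5-yl)ethenyl]-5-[(3-methylbut-2-en-1-yl)oxy]benzene-1,3-diol | Oc1cc(OCC=C(C)C)cc(O)c1/C=C/c1cc(O)cc2OC(C)(C)CCc12 | intermediate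
12 | 2-(7-hydroxy-2,2-dimethylchroman-5-yl)-6-[(3-methylbut-2-en-1-yl)oxy]-1-benzofuran-4-ol | Oc1cc(OCC=C(C)C)cc2oc(-c3cc(O)cc4OC(C)(C)CCc34)cc12 | intermediate
13 | 2-(7-hydroxy-2,2-dimethylchroman-5-yl)-7-(2-methylbut-3-en-2-yl)-1-benzofuran-4,6-diol | C=CC(C)(C)c1c(O)cc(O)c2cc(-c3cc(O)cc4c3CCC(C)(C)O4)oc12 | target

## Step count and risks

Total step count: 7. Longest linear sequence: 6 (steps 1, 2, 3, 5, 6, 7).

The three steps most likely to fail:

**Step 5 (Wittig on the unprotected aldehyde).** The phenoxide form of 9 is a weak electrophile and the ylide may be quenched or react sluggishly. The fallback sets out from 9 and returns at 11. Compound 9 is silylated (TBSCl, imidazole, DMF) to 2,6-bis(tert-butyldimethylsilyloxy)-4-[(3-methylbut-2-en-1-yl)oxy]benzaldehyde F1, a neutral and fully electrophilic aldehyde. The ylide from 10 (LiN(SiMe3)2, 2.1 equiv, THF) converts it into the bis-silyl stilbene (E)-5-{2-[2,6-bis(tert-butyldimethylsilyloxy)-4-[(3-methylbut-2-en-1-yl)oxy]phenyl]ethenyl}-2,2-dimethylchroman-7-ol F2. Tetrabutylammonium fluoride buffered with AcOH (THF, 0 °C) then frees both phenols without touching the prenyl ether, giving 11.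

**Step 6 (oxidative cyclisation of the free polyphenol).** Pd(OAc)2 may cleave the aryl prenyl ether through zerovalent palladium, the electron-rich phenols may be over-oxidised, or the 5-endo closure may stall. The fallback sets out from 6 and 9 and returns at 12; it closes the same O–C2 bond at the stilbene-oxide oxidation level, so no oxidant is needed. Bromide 6 and tetrahydrothiophene (acetone, rt) give the sulfonium salt 1-[(7-hydroxy-2,2-dimethylchroman-5-yl)methyl]thiolan-1-ium bromide F3. Its ylide (Cs2CO3, MeCN, rt) adds to aldehyde 9, and the ortho-phenoxide displaces tetrahydrothiophene from the betaine (or opens the derived epoxide). This gives racemic trans-2-(7-hydroxy-2,2-dimethylchroman-5-yl)-6-[(3-methylbut-2-en-1-yl)oxy]-2,3-dihydro-1-benzofuran-3,4-diol F4; any cis isomer behaves the same way. This doubly activated benzylic alcohol loses water on mild acid treatment (pyridinium p-toluenesulfonate, toluene, 50 °C) to give 12.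

**Step 7 (regiochemistry of the Claisen shift, C7 against C5).** If the C5 isomer or the cyclised dihydrofuran by-products dominate, the order of events is changed so that the rearrangement takes place where both ortho positions are equivalent. The fallback sets out from 9 and returns at 13.
- Heating 9 (PhNEt2, 180 °C) gives 2,4,6-trihydroxy-3-(2-methylbut-3-en-2-yl)benzaldehyde F5 as a single isomer.
- TBSCl (2.1 equiv, imidazole, DMF) silylates the two less hindered hydroxyls and leaves the one flanked by the aldehyde and the tertiary alkyl group, giving 4,6-bis(tert-butyldimethylsilyloxy)-2-hydroxy-3-(2-methylbut-3-en-2-yl)benzaldehyde F6.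
- Wittig reaction with the ylide from 10 gives (E)-5-{2-[4,6-bis(tert-butyldimethylsilyloxy)-2-hydroxy-3-(2-methylbut-3-en-2-yl)phenyl]ethenyl}-2,2-dimethylchroman-7-ol F7.
- The Pd(OAc)2/O2 cyclisation of step 6 can now use only the one free ortho-hydroxyl and gives 5-[4,6-bis(tert-butyldimethylsilyloxy)-7-(2-methylbut-3-en-2-yl)-1-benzofuran-2-yl]-2,2-dimethylchroman-7-ol F8.
- Tetrabutylammonium fluoride (THF, 0 °C) then gives 13.

## Further compounds

F1 | step 5 | 2,6-bis(tert-butyldimethylsilyloxy)-4-[(3-methylbut-2-en-1-yl)oxy]benzaldehyde | O=Cc1c(O[Si](C)(C)C(C)(C)C)cc(OCC=C(C)C)cc1O[Si](C)(C)C(C)(C)C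
F2 | step 5 | (E)-5-{2-[2,6-bis(tert-butyldimethylsilyloxy)-4-[(3-methylbut-2-en-1-yl)oxy]phenyl]ethenyl}-2,2-dimethylchroman-7-ol | CC(C)=CCOc1cc(O[Si](C)(C)C(C)(C)C)c(/C=C/c2cc(O)cc3OC(C)(C)CCc23)c(O[Si](C)(C)C(C)(C)C)c1
F3 | step 6 | 1-[(7-hydroxy-2,2-dimethylchroman-5-yl)methyl]thiolan-1-ium bromide | [Br-].Oc1cc(C[S+]2CCCC2)c2CCC(C)(C)Oc2c1
F4 | step 6 | trans-2-(7-hydroxy-2,2-dimethylchroman-5-yl)-6-[(3-methylbut-2-en-1-yl)oxy]-2,3-dihydro-1-benzofuran-3,4-diol (racemic, one enantiomer drawn) | O[C@@H]1[C@@H](c2cc(O)cc3OC(C)(C)CCc23)Oc2cc(OCC=C(C)C)cc(O)c12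
F5 | step 7 | 2,4,6-trihydroxy-3-(2-methylbut-3-en-2-yl)benzaldehyde | O=Cc1c(O)cc(O)c(C(C)(C)C=C)c1O
F6 | step 7 | 4,6-bis(tert-butyldimethylsilyloxy)-2-hydroxy-3-(2-methylbut-3-en-2-yl)benzaldehyde | O=Cc1c(O[Si](C)(C)C(C)(C)C)cc(O[Si](C)(C)C(C)(C)C)c(C(C)(C)C=C)c1O
F7 | step 7 | (E)-5-{2-[4,6-bis(tert-butyldimethylsilyloxy)-2-hydroxy-3-(2-methylbut-3-en-2-yl)phenyl]ethenyl}-2,2-dimethylchroman-7-ol | C=CC(C)(C)c1c(O)c(/C=C/c2cc(O)cc3OC(C)(C)CCc23)c(O[Si](C)(C)C(C)(C)C)cc1O[Si](C)(C)C(C)(C)C
F8 | step 7 | 5-[4,6-bis(tert-butyldimethylsilyloxy)-7-(2-methylbut-3-en-2-yl)-1-benzofuran-2-yl]-2,2-dimethylchroman-7-ol | C=CC(C)(C)c1c(O[Si](C)(C)C(C)(C)C)cc(O[Si](C)(C)C(C)(C)C)c2cc(-c3cc(O)cc4OC(C)(C)CCc34)oc12
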